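Start from slowness. Turn each rate around into minutes per molar of product, and take that cost as a sum: a fixed part, a part going as the inverse of c(starting material), and a part going as the inverse of c(partner), with one partner assumed used per product.

in all of them: free catalyst 0.84 mM
- birch: starting material 0.28 M; partner 0.63 M; run made earlier
- elm: starting material 0.63 M; partner 0.63 M; run made earlier
- flask: starting material 0.42 M; partner 0.630 M

| run | time / min | product / % | starting material / % |
|---|---|---|---|
| birch | 0.500 | 27.3 | 72.0 |
| birch | 1.50 | 74.1 | 25.4 |
| birch | 3.00 | 100.1 | 0.1 |
| birch | 4.00 | 100.3 | 0 |
| birch | 6.00 | 99.6 | 0.1 |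
| elm | 0.500 | 13.2 | 86.3 |
| elm | 1.50 | 36.7 | 62.9 |
| elm | 3.00 | 65.0 | 34.3 |
| elm | 4.00 | 78.5 | 22.0 |
| elm | 6.00 | 92.5 | 7.2 |

(each reading ± 0.3 percentage points)

1. apparent order in free catalyst when 20 % of the starting material are converted (percent change of the rate of making product for one percent more free catalyst charged)
2. apparent order in partner when 20 % of the starting material are converted (percent change of the rate of making product for one percent more partner charged)

- no earlier run changes the charge of free catalyst; that part of a forecast is a guess
- no earlier run changes the charge of partner; that part of a forecast is a guess

Read the rates off the product columns. Elm gives 0.148 M min⁻¹ between 0.500 min and 1.50 min, then 0.0851 M min⁻¹ between 3.00 min and 4.00 min. Birch gives 0.131 M min⁻¹ between 0.500 min and 1.50 min. Elm's two rates put the two reagent coefficients together at 1.43 min. Birch splits off 0.187 min for starting material, which leaves 1.24 min for partner and a fixed part, written as its inverse, a top rate of 0.269 M min⁻¹.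

At 20 % conversion the sum puts the flask at a rate of 0.153 M min⁻¹. Multiply the partner term by that rate to get 0.346, the partner share: the percent gain in rate for one percent more c(partner) at that moment. One percent more charged raises c(partner) there by 1.15 percent, so commit to an order of 0.400.

Test whether one number is enough: it isn't, since no run changes free catalyst, so the share is silent there and 1 is a bare guess.

The forecast says 0.35 for partner, below my figure, and 1 for free catalyst, with the words “Catalyst was never varied”.

The flask gives 0.39 for partner and 0.87 for free catalyst.

    starting material + catalyst intermediate A → catalyst intermediate B (k = 88.0 M⁻¹ s⁻¹)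
    partner + free catalyst → catalyst intermediate A (k = 70.0 M⁻¹ s⁻¹)
    2 free catalyst ⇌ resting dimer, settled at all times (K = 14000 M⁻¹)
    catalyst intermediate B → free catalyst + product (k = 4.70 s⁻¹)

In the flask the share of 0.346, stepped up for the charge to 0.400, stands against 0.39. On elm between 1.50 min and 3.00 min, an interval the sum was not fitted to, taking c(partner) equal to c(starting material), the sum gives a rate of 0.119 M min⁻¹ against 0.119 M min⁻¹ read, and a partner share of 0.483, above the flask's 0.346. In the flask, the steps of the round ran together, each with half its turnover up to 5.00 min done by about 1.38 min, while starting material fell from 80.7 % at 0.500 min to 18.8 % at 2.50 min, with resting dimer at 15.5 % of the catalyst at 0.518 min. By 5.00 min starting material, the limiting reagent, stood at 0 %, partner at 33 %, and catalyst intermediate A held >99.9 % of the catalyst.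

The runs come from a simulation with constants of no real substance, noise included.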